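**Plan**
Numbering: unit 1 = rings A/C/B (O1, C2, C3, C4, C4a, C8a; ring B = 4-methoxyphenyl). Unit 2 = rings D/F/E (double-primed locants; ring E = 4-hydroxyphenyl).
Cuts: (a) five benzyl-type O–C bonds. (b) C2–C3 of ring C, with C2 re-attached to C4; this contracts ring C to a 3-hydroxy-2-aryl-2,3-dihydrobenzofuran that carries C3 as the outer carbon of an (E)-alkylidene on ring F. (c) C3=C3″ (aldol condensation). (d) C2–C4 (photocyclisation). (e) C2″–ring E (conjugate addition).
Enabling feature: C2 is benzylic to ring B and bound to O1, so an oxygen radical on C4 breaks only C4–C2. C3 lies β to C4″=O within the 1,4-diketone C4–C3–C3″–C4″, so the C3=C3″ bond takes the C2 radical back at C3 and the five-membered ring becomes ring C.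
Forward order: ring F first (chromone, then flavanone 6). Ring A comes from tris-PMB phloroglucinol, one PMB group of which becomes C2 and ring B on closure of the five-membered ring. Then union at C3=C3″, ring expansion to ring C, and hydrogenolysis.
Stereochemistry: C2″ comes from a rhodium-catalysed asymmetric 1,4-addition. C3, C2 and C3″ are all set in the ring expansion under control of the pseudo-axial ring E on C2″.

Key step: step 12

Remark: the two stereocentres of the dihydrobenzofuran ring (later C2 and C4) are erased in step 12. Compounds 12–14 and 16–19 are therefore carried as stereoisomer mixtures at these centres, and their SMILES leave them open.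

Step 1
Reactants: 1 2,4,6-trihydroxyacetophenone
Product: 2 1-[2,4-bis(benzyloxy)-6-hydroxyphenyl]ethanone
Conditions: BnBr (2.1 equiv), K2CO3, DMF, 25 °C
Reagents that add atoms: benzyl bromide, BrCc1ccccc1
Why: Williamson ether synthesis in which the hydroxyl hydrogen-bonded to the acetyl C=O is the least nucleophilic and should stay free with two equivalents of bromide.

Step 2
Reactants: 2 1-[2,4-bis(benzyloxy)-6-hydroxyphenyl]ethanone
Product: 4 5,7-bis(benzyloxy)-4H-chromen-4-one, via enaminone 3 (not isolated)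
Conditions: Me2NCH(OMe)2, toluene, 100 °C; then conc. HCl, CH2Cl2, 40 °C
Reagents that add atoms: N,N-dimethylformamide dimethyl acetal, COC(OC)N(C)C
Why: Enaminone route to chromones, in which condensation at the acetyl CH3 is followed by acid-induced addition–elimination of the free phenol, closing ring F at the chromone level.

Step 3
Reactants: 4 5,7-bis(benzyloxy)-4H-chromen-4-one; 5 4-(benzyloxy)phenylboronic acid
Product: 6 (2S)-5,7-bis(benzyloxy)-2-[4-(benzyloxy)phenyl]chroman-4-one
Conditions: [RhCl(C2H4)2]2 (1.5 mol %), (S)-MeO-F12-BIPHEP (3.3 mol %), KOH (10 mol %), toluene/H2O, 20 °C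
Reagents that add atoms: none
Why: Hayashi–Miyaura asymmetric 1,4-addition, a reaction type shown on 5,7-dioxygenated chromones, in which the (S)-bisphosphine should by analogy with cyclic enones direct the aryl group to the face that gives 2S, while the nearly neutral cold medium avoids retro-oxa-Michael racemisation.

Step 4
Reactants: 7 phloroglucinol
Product: 8 1,3,5-tris[(4-methoxybenzyl)oxy]benzene
Conditions: PMBCl (3.3 equiv), K2CO3, DMF, 60 °C
Reagents that add atoms: 4-methoxybenzyl chloride, COc1ccc(CCl)cc1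
Why: Threefold Williamson etherification that gives a symmetric tris-ether, so the two positions ortho to the later acyl group are equivalent.

Step 5
Reactants: 8 1,3,5-tris[(4-methoxybenzyl)oxy]benzene
Product: 9 2-bromo-1,3,5-tris[(4-methoxybenzyl)oxy]benzene
Conditions: NBS (1.0 equiv), MeCN, −10 °C, dark
Reagents that add atoms: N-bromosuccinimide, O=C1CCC(=O)N1Br
Why: Electrophilic aromatic bromination should occur on the central trialkoxybenzene ring, which is far more electron-rich than the anisyl rings, and one equivalent in the cold should stop at the monobromide.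

Step 6
Reactants: 9 2-bromo-1,3,5-tris[(4-methoxybenzyl)oxy]benzene
Product: 11 methyl oxo{2,4,6-tris[(4-methoxybenzyl)oxy]phenyl}acetate, via aryllithium 10 (not isolated)
Conditions: n-BuLi (1.05 equiv), THF, −78 °C; cannulated into (CO2Me)2 (3 equiv), THF, −78 °C
Reagents that add atoms: dimethyl oxalate, COC(=O)C(=O)OC; n-butyllithium, [Li]CCCC (lithium of 10 only)
Why: Bromine–lithium exchange outruns benzylic deprotonation at −78 °C, and the hindered aryllithium should acylate excess dimethyl oxalate only once to give the α-keto ester.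

Step 7
Reactants: 11 methyl oxo{2,4,6-tris[(4-methoxybenzyl)oxy]phenyl}acetate
Product: 12 methyl 3-hydroxy-2-(4-methoxyphenyl)-4,6-bis[(4-methoxybenzyl)oxy]-2,3-dihydro-1-benzofuran-3-carboxylate (stereoisomer mixture)
Conditions: hν (365 nm LEDs), degassed benzene (0.01 M), 20 °C
Reagents that add atoms: none
Why: Norrish–Yang-type photocyclisation known for ortho-benzyloxyphenylglyoxylates, in which the excited keto C=O abstracts a benzylic δ-hydrogen of an ortho OCH2Ar group and the 1,5-biradical closes the C2–C4 bond; the two ortho PMB groups are equivalent, so only one constitution can form, and the new stereocentres need no control.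

Step 8
Reactants: 12 methyl 3-hydroxy-2-(4-methoxyphenyl)-4,6-bis[(4-methoxybenzyl)oxy]-2,3-dihydro-1-benzofuran-3-carboxylate
Product: 13 methyl 2-(4-methoxyphenyl)-4,6-bis[(4-methoxybenzyl)oxy]-3-[(triethylsilyl)oxy]-2,3-dihydro-1-benzofuran-3-carboxylate
Conditions: TESOTf, 2,6-lutidine, CH2Cl2, −78 to 0 °C
Reagents that add atoms: triethylsilyl trifluoromethanesulfonate, CC[Si](CC)(CC)OS(=O)(=O)C(F)(F)F
Why: Silyl triflate silylation of a hindered tertiary alcohol, which blocks α-ketol shift and alkoxide chemistry in the next two steps, while the neighbouring ester retards ionisation at the carbinol carbon.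

Step 9
Reactants: 13 methyl 2-(4-methoxyphenyl)-4,6-bis[(4-methoxybenzyl)oxy]-3-[(triethylsilyl)oxy]-2,3-dihydro-1-benzofuran-3-carboxylate
Product: 14 2-(4-methoxyphenyl)-4,6-bis[(4-methoxybenzyl)oxy]-3-[(triethylsilyl)oxy]-2,3-dihydro-1-benzofuran-3-carbaldehyde
Conditions: i-Bu2AlH (1.2 equiv), toluene, −78 °C; aq potassium sodium tartrate
Reagents that add atoms: none
Why: Partial ester reduction, in which the aluminium hemiacetal next to the quaternary α-silyloxy carbon should persist at −78 °C and collapse to the aldehyde (the future C3) only on work-up.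

Step 10
Reactants: 6 (2S)-5,7-bis(benzyloxy)-2-[4-(benzyloxy)phenyl]chroman-4-one; 14 2-(4-methoxyphenyl)-4,6-bis[(4-methoxybenzyl)oxy]-3-[(triethylsilyl)oxy]-2,3-dihydro-1-benzofuran-3-carbaldehyde
Product: 18 (2R,3E)-5,7-bis(benzyloxy)-2-[4-(benzyloxy)phenyl]-3-({2-(4-methoxyphenyl)-4,6-bis[(4-methoxybenzyl)oxy]-3-[(triethylsilyl)oxy]-2,3-dihydro-1-benzofuran-3-yl}methylidene)chroman-4-one, via lithium enolate 15 (not isolated), via lithium aldolate 16 (not isolated), via aldol acetate 17 (not isolated)
Conditions: LiN(SiMe3)2 (1.05 equiv), THF, −78 °C; 14; Ac2O (3 equiv), −78 to 0 °C; DBU (3 equiv), 0 °C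
Reagents that add atoms: lithium hexamethyldisilazide, [Li]N([Si](C)(C)C)[Si](C)(C)C (lithium of 15 and 16 only); acetic anhydride, CC(=O)OC(C)=O (acetyl of 17 only)
Why: Directed aldol condensation in which the cold lithium enolate adds to the non-enolisable aldehyde anti to ring E, immediate acetylation blocks retro-aldol and silyl migration, and E1cB loss of acetate should give the E-alkylidene (large group anti to C4″=O) with C2″ spatially unchanged (2R only through a change of CIP ranking).

Step 11
Reactants: 18 the triethylsilyl-protected (2R,3E)-alkylidene flavanone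
Product: 19 (2R,3E)-5,7-bis(benzyloxy)-2-[4-(benzyloxy)phenyl]-3-({3-hydroxy-2-(4-methoxyphenyl)-4,6-bis[(4-methoxybenzyl)oxy]-2,3-dihydro-1-benzofuran-3-yl}methylidene)chroman-4-one
Conditions: HF·pyridine, pyridine, THF, 0 °C; crude product used at once
Reagents that add atoms: none
Why: Fluoride-driven Si–O cleavage in a pyridine-buffered medium, chosen so that the tertiary, electron-rich benzylic alcohol is neither ionised nor converted into its alkoxide.

Step 12
Reactants: 19 the tertiary allylic alcohol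
Product: 21 (2S,3R,2″S,3″S)-5″,7″,4‴-tris(benzyloxy)-4′-methoxy-5,7-bis[(4-methoxybenzyl)oxy]-3,3″-biflavanone, via ring-opened benzylic radical 20 (not isolated)
Conditions: [Ir(dF(CF3)ppy)2(bpy)]PF6 (2 mol %), 2,4,6-triisopropylbenzenethiol (20 mol %), 2,4,6-collidine (2 equiv), degassed CH2Cl2 (0.01 M), 450 nm LEDs, 10 °C
Reagents that add atoms: none
Why: The excited iridium complex oxidises ring A, the only non-acylated trioxygenated arene, collidine removes the adjacent O–H proton (proton-coupled electron transfer), and the resulting C4–O radical cleaves the C4–C2 bond, since only C2 leaves as a stabilised radical (benzylic to ring B, α to O1) and the cleavage relieves the congested five-membered ring while creating the aryl ketone C4=O. Radical 20 adds through C2 to C3 of the unmasked enedione C4(=O)–C3=C3″–C4″(=O), the α-keto radical at C3″ takes hydrogen from the thiol, and the thiyl radical is reduced by the reduced photocatalyst and reprotonated, so the step is a redox-neutral isomerisation. The closest known reaction type is the photocatalytic n+1 ring expansion of cyclic tertiary allylic alcohols by alkoxy-radical β-scission and Giese-type re-closure on the enone set free. Ring C closes 6-exo-trig at the CH terminus C3, which is β to C4″=O and polarity-matched to the nucleophilic radical, whereas 7-endo attack at the fully substituted C3″ is disfavoured. Allylic strain with the E-alkylidene holds ring E pseudo-axial on C2″, so ring A and its tethered radical should reach C3 only from the opposite face (3R), ring B then lies over the vinylic hydrogen rather than over ring F (2,3-trans, 2S), and the bulky thiol delivers hydrogen to C3″ again anti to ring E (2″,3″-cis, 3″S), a kinetic outcome that collidine is too weak a base to erase. The step needs ring closure to outrun hydrogen transfer to 20 (secured by catalytic thiol and the doubly activated acceptor), retention of the E geometry, and no re-oxidation of the product, whose ring A is deactivated by the new C4=O.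

Step 13
Reactants: 21 the pentaprotected biflavanone
Product: 22 (2S,3R,2″S,3″S)-5,7,5″,7″,4‴-pentahydroxy-4′-methoxy-3,3″-biflavanone (target)
Conditions: H2 (1 atm), Pd/C (10 wt %), EtOAc/MeOH, 20 °C
Reagents that add atoms: none
Why: Hydrogenolysis of three benzyl and two 4-methoxybenzyl aryl ethers under neutral conditions, which should leave the methyl ether, both ketones and the base-labile centres C3 and C3″ untouched.

**Compound list**
1 | 2,4,6-trihydroxyacetophenone | CC(=O)c1c(O)cc(O)cc1O | starting material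
2 | 1-[2,4-bis(benzyloxy)-6-hydroxyphenyl]ethanone | CC(=O)c1c(O)cc(OCc2ccccc2)cc1OCc1ccccc1 | intermediate
3 | (E)-1-[2,4-bis(benzyloxy)-6-hydroxyphenyl]-3-(dimethylamino)prop-2-en-1-one | CN(C)/C=C/C(=O)c1c(O)cc(OCc2ccccc2)cc1OCc1ccccc1 | intermediate
4 | 5,7-bis(benzyloxy)-4H-chromen-4-one | O=c1ccoc2cc(OCc3ccccc3)cc(OCc3ccccc3)c12 | intermediate
5 | 4-(benzyloxy)phenylboronic acid | OB(O)c1ccc(OCc2ccccc2)cc1 | starting material
6 | (2S)-5,7-bis(benzyloxy)-2-[4-(benzyloxy)phenyl]chroman-4-one | O=C1C[C@@H](c2ccc(OCc3ccccc3)cc2)Oc2cc(OCc3ccccc3)cc(OCc3ccccc3)c12 | intermediate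
7 | phloroglucinol | Oc1cc(O)cc(O)c1 | starting material
8 | 1,3,5-tris[(4-methoxybenzyl)oxy]benzene | COc1ccc(COc2cc(OCc3ccc(OC)cc3)cc(OCc3ccc(OC)cc3)c2)cc1 | intermediate
9 | 2-bromo-1,3,5-tris[(4-methoxybenzyl)oxy]benzene | COc1ccc(COc2cc(OCc3ccc(OC)cc3)c(Br)c(OCc3ccc(OC)cc3)c2)cc1 | intermediate
10 | 2,4,6-tris[(4-methoxybenzyl)oxy]phenyllithium | [Li]c1c(OCc2ccc(OC)cc2)cc(OCc2ccc(OC)cc2)cc1OCc1ccc(OC)cc1 | intermediate
11 | methyl oxo{2,4,6-tris[(4-methoxybenzyl)oxy]phenyl}acetate | COC(=O)C(=O)c1c(OCc2ccc(OC)cc2)cc(OCc2ccc(OC)cc2)cc1OCc1ccc(OC)cc1 | intermediate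
12 | methyl 3-hydroxy-2-(4-methoxyphenyl)-4,6-bis[(4-methoxybenzyl)oxy]-2,3-dihydro-1-benzofuran-3-carboxylate, stereoisomer mixture | COC(=O)C1(O)C(c2ccc(OC)cc2)Oc2cc(OCc3ccc(OC)cc3)cc(OCc3ccc(OC)cc3)c21 | intermediate
13 | 3-O-triethylsilyl ether of 12 | COC(=O)C1(O[Si](CC)(CC)CC)C(c2ccc(OC)cc2)Oc2cc(OCc3ccc(OC)cc3)cc(OCc3ccc(OC)cc3)c21 | intermediate
14 | 2-(4-methoxyphenyl)-4,6-bis[(4-methoxybenzyl)oxy]-3-[(triethylsilyl)oxy]-2,3-dihydro-1-benzofuran-3-carbaldehyde | O=CC1(O[Si](CC)(CC)CC)C(c2ccc(OC)cc2)Oc2cc(OCc3ccc(OC)cc3)cc(OCc3ccc(OC)cc3)c21 | intermediate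
15 | lithium enolate of 6 (2S) | [Li]OC1=C[C@@H](c2ccc(OCc3ccccc3)cc2)Oc2cc(OCc3ccccc3)cc(OCc3ccccc3)c12 | intermediate
16 | lithium aldolate from 15 and 14, ring F 2,3-trans, carbinol centre open | [Li]OC([C@H]1C(=O)c2c(OCc3ccccc3)cc(OCc3ccccc3)cc2O[C@@H]1c1ccc(OCc2ccccc2)cc1)C1(O[Si](CC)(CC)CC)C(c2ccc(OC)cc2)Oc2cc(OCc3ccc(OC)cc3)cc(OCc3ccc(OC)cc3)c21 | intermediate
17 | acetate of the aldol 16 | CC(=O)OC([C@H]1C(=O)c2c(OCc3ccccc3)cc(OCc3ccccc3)cc2O[C@@H]1c1ccc(OCc2ccccc2)cc1)C1(O[Si](CC)(CC)CC)C(c2ccc(OC)cc2)Oc2cc(OCc3ccc(OC)cc3)cc(OCc3ccc(OC)cc3)c21 | intermediate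
18 | (2R,3E)-3-alkylidene flavanone, triethylsilyl ether (name in step 10) | O=C1/C(=C/C2(O[Si](CC)(CC)CC)C(c3ccc(OC)cc3)Oc3cc(OCc4ccc(OC)cc4)cc(OCc4ccc(OC)cc4)c32)[C@@H](c2ccc(OCc3ccccc3)cc2)Oc2cc(OCc3ccccc3)cc(OCc3ccccc3)c12 | intermediate
19 | (2R,3E)-3-alkylidene flavanone, free tertiary allylic alcohol (name in step 11) | O=C1/C(=C/C2(O)C(c3ccc(OC)cc3)Oc3cc(OCc4ccc(OC)cc4)cc(OCc4ccc(OC)cc4)c32)[C@@H](c2ccc(OCc3ccccc3)cc2)Oc2cc(OCc3ccccc3)cc(OCc3ccccc3)c12 | intermediate
20 | ring-opened (E)-enedione carrying the α-aryloxy-4-methoxybenzyl radical at C2 | O=C1/C(=C/C(=O)c2c(O[CH]c3ccc(OC)cc3)cc(OCc3ccc(OC)cc3)cc2OCc2ccc(OC)cc2)[C@@H](c2ccc(OCc3ccccc3)cc2)Oc2cc(OCc3ccccc3)cc(OCc3ccccc3)c12 | intermediate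
21 | (2S,3R,2″S,3″S)-5″,7″,4‴-tris(benzyloxy)-4′-methoxy-5,7-bis[(4-methoxybenzyl)oxy]-3,3″-biflavanone | COc1ccc([C@H]2Oc3cc(OCc4ccc(OC)cc4)cc(OCc4ccc(OC)cc4)c3C(=O)[C@@H]2[C@@H]2C(=O)c3c(OCc4ccccc4)cc(OCc4ccccc4)cc3O[C@@H]2c2ccc(OCc3ccccc3)cc2)cc1 | intermediate
22 | (2S,3R,2″S,3″S)-5,7,5″,7″,4‴-pentahydroxy-4′-methoxy-3,3″-biflavanone | COc1ccc([C@H]2Oc3cc(O)cc(O)c3C(=O)[C@@H]2[C@@H]2C(=O)c3c(O)cc(O)cc3O[C@@H]2c2ccc(O)cc2)cc1 | target

Total step count: 13. Longest linear sequence: 10 steps (steps 4 to 13).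

**Steps most likely to fail**

Step 12. Three processes may go wrong.
- Triplet energy transfer from the photocatalyst could isomerise the C3=C3″ bond before cleavage, which would cost the facial control at C3.
- The thiyl radical could abstract the doubly activated C2″–H.
- Hydrogen could be transferred to the ring-opened radical before ring closure.

The fallback is ionic and runs in the dark. It sets out from silyl ether 18, so it also bypasses the acid-labile alcohol 19, and it returns at 21. TMSOTf and 2,6-di-tert-butyl-4-methylpyridine in CH2Cl2 at −78 °C silylate C4″=O, so that the enone becomes an electron sink. C2 then leaves C4 as the oxocarbenium ion stabilised by ring B and O1. The bis-silyl dienol ether closes on this ion through C3 in a Mukaiyama-aldol-type, Petasis–Ferrier-like recombination. This should give the ring-expanded ring-F trimethylsilyl enol ether F1. Protonation of F1 with HF·pyridine at −78 °C, anti to ring E, should then give 21. In this way the C3″ protonation becomes a separate event that can be tuned on its own.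

Step 10. Four processes may go wrong.
- The aldol addition at the neopentyl-type aldehyde could reverse.
- The silyl group could migrate to the new alkoxide.
- The ring-F phenoxide could be lost from the enolate by β-elimination, which would racemise C2″.
- Base could move the exocyclic double bond into ring F.

The fallback sets out from enaminone 3, aldehyde 14 and boronic acid 5, and returns at 18. It makes the C3–C3″ bond by irreversible addition of an sp2 organomagnesium and sets C2″ afterwards. Iodine in CHCl3 converts 3 into 5,7-bis(benzyloxy)-3-iodo-4H-chromen-4-one F2. Exchange with i-PrMgCl·LiCl (THF, −40 °C) gives the chromon-3-ylmagnesium chloride F3. This adds to 14 to give the secondary alcohol F4. Ac2O, DMAP and pyridine give the acetate F5. Asymmetric 1,4-addition of 5 at C2″ with the catalyst of step 3, followed by β-acetoxy elimination from the rhodium enolate, should give 18 directly.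

Step 7. Two processes may go wrong.
- A low-lying charge-transfer excited state of the trialkoxyaryl keto ester could decay without hydrogen transfer.
- The 1,5-biradical could fragment instead of closing.

The fallback is a thermal carbene route that sets out from 11 and returns at 12. Condensation with TsNHNH2 gives the tosylhydrazone F6. DBU (Bamford–Stevens reaction) gives the aryldiazoacetate F7. Rh2(OAc)4-catalysed intramolecular 1,5 C–H insertion into a benzylic OCH2 group gives methyl 2-(4-methoxyphenyl)-4,6-bis[(4-methoxybenzyl)oxy]-2,3-dihydro-1-benzofuran-3-carboxylate F8. KN(SiMe3)2 (THF, −78 °C) gives the potassium enolate F9, and oxidation with 2-(phenylsulfonyl)-3-phenyloxaziridine gives 12.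

**Further compounds**
F1 | step 12 | ring-F trimethylsilyl enol ether of 21 (C2, C3 and C2″ as in 21) | COc1ccc([C@H]2Oc3cc(OCc4ccc(OC)cc4)cc(OCc4ccc(OC)cc4)c3C(=O)[C@@H]2C2=C(O[Si](C)(C)C)c3c(OCc4ccccc4)cc(OCc4ccccc4)cc3O[C@@H]2c2ccc(OCc3ccccc3)cc2)cc1
F2 | step 10 | 5,7-bis(benzyloxy)-3-iodo-4H-chromen-4-one | O=c1c(I)coc2cc(OCc3ccccc3)cc(OCc3ccccc3)c12
F3 | step 10 | [5,7-bis(benzyloxy)-4-oxo-4H-chromen-3-yl]magnesium chloride | Cl[Mg]c1coc2cc(OCc3ccccc3)cc(OCc3ccccc3)c2c1=O
F4 | step 10 | secondary alcohol from F3 and 14 | OC(c1coc2cc(OCc3ccccc3)cc(OCc3ccccc3)c2c1=O)C1(O[Si](CC)(CC)CC)C(c2ccc(OC)cc2)Oc2cc(OCc3ccc(OC)cc3)cc(OCc3ccc(OC)cc3)c21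
F5 | step 10 | acetate of F4 | CC(=O)OC(c1coc2cc(OCc3ccccc3)cc(OCc3ccccc3)c2c1=O)C1(O[Si](CC)(CC)CC)C(c2ccc(OC)cc2)Oc2cc(OCc3ccc(OC)cc3)cc(OCc3ccc(OC)cc3)c21
F6 | step 7 | tosylhydrazone of 11 | COC(=O)C(=NNS(=O)(=O)c1ccc(C)cc1)c1c(OCc2ccc(OC)cc2)cc(OCc2ccc(OC)cc2)cc1OCc1ccc(OC)cc1
F7 | step 7 | methyl diazo{2,4,6-tris[(4-methoxybenzyl)oxy]phenyl}acetate | COC(=O)C(=[N+]=[N-])c1c(OCc2ccc(OC)cc2)cc(OCc2ccc(OC)cc2)cc1OCc1ccc(OC)cc1
F8 | step 7 | methyl 2-(4-methoxyphenyl)-4,6-bis[(4-methoxybenzyl)oxy]-2,3-dihydro-1-benzofuran-3-carboxylate | COC(=O)C1C(c2ccc(OC)cc2)Oc2cc(OCc3ccc(OC)cc3)cc(OCc3ccc(OC)cc3)c21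
F9 | step 7 | potassium enolate of F8 | COC(O[K])=C1C(c2ccc(OC)cc2)Oc2cc(OCc3ccc(OC)cc3)cc(OCc3ccc(OC)cc3)c21
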